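**Assumption:** the SMILES is read as drawn (carbinol carbon C1 of the cyclopenta[b]chromene unit is S; cyclopentane exo-fused to the oxygen bridge; C1–OH on the bridge side). Which antipode of the carbene catalyst gives (S)-10 is settled by a trial with both commercial antipodes.

## Retrosynthetic overview

1. Last ring-forming event: both C–C bonds of the oxa-bridged six-membered ring are made in one exo Diels–Alder reaction of a 1-aryl-isobenzofuran (made in the flask) with an enantiopure cyclopenta[b]chromenone alkene; MOM removal follows.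
2. Key disconnection: the C1–C2 bond of the cyclopentene ring. A carbene catalyst turns the vinyl terminus of a 2-vinylchromone (a natural acceptor carbon) into a donor (deoxy-Breslow, vinylogous homoenolate type), which closes onto the keto carbon of a 3-methoxalyl group and sets the C1 carbinol centre that controls all other stereocentres.
3. The 2-vinyl-3-methoxalylchromone comes from 3,5-dihydroxybenzyl alcohol by ortho-lithiation/acetylation, enaminone formation, oxalylation–cyclisation and methylenation.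
4. The isobenzofuran precursor (diaryl carbinol with an ortho acetal) comes from lithiated resorcinol bis-MOM ether and a mono-acetal phthalaldehyde made by Comins ortho-lithiation of an ether of 2,5-dihydroxy-4-methylbenzaldehyde.
5. Ring order: benzene rings bought → pyranone → cyclopentene (key step) → furan (isobenzofuran) → oxa-bridge and carbocycle together in the cycloaddition.

## Route

**Step 1**
Reactants: 1 3,5-dihydroxybenzyl alcohol
Product: 2 1,3-bis(methoxymethoxy)-5-[(methoxymethoxy)methyl]benzene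
Conditions: MOMCl (3.6 equiv), i-Pr2NEt, CH2Cl2, 0 °C → rt
Reagents that add atoms: chloromethyl methyl ether, COCCl
Why: Base-mediated O-alkylation (MOM acetal formation) of both phenols and the primary alcohol; no stereocentre.

**Step 2**
Reactants: 2 1,3-bis(methoxymethoxy)-5-[(methoxymethoxy)methyl]benzene
Product: 5 1-[2-hydroxy-6-(methoxymethoxy)-4-[(methoxymethoxy)methyl]phenyl]ethan-1-one, via aryllithium 3 (not isolated), via bis-MOM ketone 4 (not isolated)
Conditions: n-BuLi, TMEDA, THF, 0 °C; AcN(OMe)Me, −78 °C → rt; then 1 M HCl, MeOH, rt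
Reagents that add atoms: N-methoxy-N-methylacetamide, CC(=O)N(C)OC
Why: Directed ortho-metalation removes the proton flanked by both OMOM groups, the Weinreb acylation stops at the ketone, and acid methanolysis cleaves only the first MOM ether because the freed phenol then locks the carbonyl in a hydrogen bond (chelation-assisted mono-deprotection).

**Step 3**
Reactants: 5 1-[2-hydroxy-6-(methoxymethoxy)-4-[(methoxymethoxy)methyl]phenyl]ethan-1-one
Product: 6 (2E)-3-(dimethylamino)-1-[2-hydroxy-6-(methoxymethoxy)-4-[(methoxymethoxy)methyl]phenyl]but-2-en-1-one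
Conditions: MeC(OMe)2NMe2 (2 equiv), toluene, 90 °C
Reagents that add atoms: N,N-dimethylacetamide dimethyl acetal, COC(C)(OC)N(C)C
Why: Condensation of the methyl ketone with the amide acetal gives the thermodynamic E enaminone (enaminone formation) while the hydrogen-bonded phenol stays free.

**Step 4**
Reactants: 6 (2E)-3-(dimethylamino)-1-[2-hydroxy-6-(methoxymethoxy)-4-[(methoxymethoxy)methyl]phenyl]but-2-en-1-one
Product: 7 methyl 2-[5-(methoxymethoxy)-7-[(methoxymethoxy)methyl]-2-methyl-4-oxo-4H-chromen-3-yl]-2-oxoacetate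
Conditions: ClCOCO2Me, pyridine, CH2Cl2, 0 °C → rt
Reagents that add atoms: methyl chlorooxoacetate, COC(=O)C(Cl)=O
Why: C-acylation of the enaminone α-carbon followed by attack of the phenol on the iminium carbon and loss of dimethylamine (enaminone chromone synthesis, the established way to 3-methoxalylchromones) fixes the methyl group at C2 and the keto ester at C3 without ambiguity.

**Step 5**
Reactants: 7 methyl 2-[5-(methoxymethoxy)-7-[(methoxymethoxy)methyl]-2-methyl-4-oxo-4H-chromen-3-yl]-2-oxoacetate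
Product: 9 methyl 2-[2-ethenyl-5-(methoxymethoxy)-7-[(methoxymethoxy)methyl]-4-oxo-4H-chromen-3-yl]-2-oxoacetate, via Mannich base 8 (not isolated)
Conditions: (CH2O)n, PhNHMe·CF3CO2H, THF, 65 °C (the amine salt is regenerated)
Reagents that add atoms: paraformaldehyde (formaldehyde), C=O
Why: Mannich condensation at the doubly vinylogous, acidic 2-methyl group and E1cB loss of N-methylaniline (Gras-type methylenation) give the 2-vinylchromone.

**Step 6 (key step)**
Reactants: 9 methyl 2-[2-ethenyl-5-(methoxymethoxy)-7-[(methoxymethoxy)methyl]-4-oxo-4H-chromen-3-yl]-2-oxoacetate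
Product: 10 methyl (1S)-1-hydroxy-8-(methoxymethoxy)-6-[(methoxymethoxy)methyl]-9-oxo-1,9-dihydrocyclopenta[b]chromene-1-carboxylate
Conditions: chiral aminoindanol-derived N-mesityl triazolium salt (20 mol %), Cs2CO3 (20 mol %), 4 Å MS, THF (0.02 M), rt
Reagents that add atoms: none
Why: Proposed new method: the carbene adds 1,6 to the vinyl terminus of the dienone, proton transfer (carbonate/bicarbonate shuttle) gives the deoxy-Breslow ene-1,1-diamine in which this normally electrophilic carbon is a donor (a vinylogous homoenolate-type synthon), it closes 5-exo onto the electrophilic keto carbon of the α-keto ester, and E1cB loss of the azolium (acidic ring CH2) restores the alkene and frees the catalyst; the chiral azolium sits on the attacking carbon next to the forming quaternary carbinol and sets (S)-C1; closest known chemistry is the carbene-catalysed umpolung of Michael acceptors through deoxy-Breslow intermediates (ring-closing β-alkylation of enoates, enantioselective Rauhut–Currier-type cyclisations) and the intramolecular Morita–Baylis–Hillman reaction.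

**Step 7**
Reactants: 11 2,5-dimethoxy-4-methylbenzaldehyde
Product: 12 2,5-dihydroxy-4-methylbenzaldehyde
Conditions: BBr3 (2.5 equiv), CH2Cl2, −78 °C → rt; H2O
Reagents that add atoms: none
Why: Lewis acid cleavage of both aryl methyl ethers (BBr3 demethylation), which the aldehyde tolerates at low temperature.

**Step 8**
Reactants: 12 2,5-dihydroxy-4-methylbenzaldehyde, 13 3-methylbutane-1,3-diol
Product: 14 2-hydroxy-5-(3-hydroxy-3-methylbutoxy)-4-methylbenzaldehyde
Conditions: PPh3, DIAD, THF, 0 °C → rt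
Reagents that add atoms: none
Why: Mitsunobu etherification couples only the free 5-OH with the primary alcohol, because the 2-OH is hydrogen-bonded to the aldehyde and the tertiary alcohol is inert.

**Step 9**
Reactants: 14 2-hydroxy-5-(3-hydroxy-3-methylbutoxy)-4-methylbenzaldehyde
Product: 15 5-(3-hydroxy-3-methylbutoxy)-2-(methoxymethoxy)-4-methylbenzaldehyde
Conditions: MOMCl (1.3 equiv), i-Pr2NEt, CH2Cl2, 0 °C → rt
Reagents that add atoms: chloromethyl methyl ether, COCCl
Why: MOM protection of the remaining phenol; the tertiary alcohol reacts far more slowly.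

**Step 10**
Reactants: 15 5-(3-hydroxy-3-methylbutoxy)-2-(methoxymethoxy)-4-methylbenzaldehyde
Product: 18 2-(diethoxymethyl)-3-(3-hydroxy-3-methylbutoxy)-6-(methoxymethoxy)-4-methylbenzaldehyde, via amino alkoxide 16 (not isolated), via ortho-lithiated amino alkoxide 17 (not isolated)
Conditions: LiN(Me)CH2CH2NMe2 (2.2 equiv, from the amine and n-BuLi), THF, −20 °C; n-BuLi (3 equiv), −20 → 0 °C; PhOCH(OEt)2, −78 °C → rt; H2O
Reagents that add atoms: diethyl phenyl orthoformate, CCOC(OCC)Oc1ccccc1
Why: Comins protocol: the lithium amide masks the aldehyde as an α-amino alkoxide that, together with the ether oxygen, directs ortho-lithiation to the only C–H flanked by both, the aryllithium displaces phenoxide from the orthoformate (Bodroux–Chichibabin-type acetal synthesis), and water returns the aldehyde so that the two formyl carbons stay differentiated.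

**Step 11**
Reactants: 18 2-(diethoxymethyl)-3-(3-hydroxy-3-methylbutoxy)-6-(methoxymethoxy)-4-methylbenzaldehyde
Product: 19 4-[2-(diethoxymethyl)-3-formyl-4-(methoxymethoxy)-6-methylphenoxy]-2-methylbutan-2-yl acetate
Conditions: Ac2O, DMAP, Et3N, CH2Cl2, 40 °C
Reagents that add atoms: acetic anhydride, CC(=O)OC(C)=O
Why: DMAP-catalysed acylation of the tertiary alcohol, the only hydroxyl present, under basic conditions that spare the acetal and MOM ether.

**Step 12**
Reactants: 20 resorcinol
Product: 21 1,3-bis(methoxymethoxy)benzene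
Conditions: MOMCl (2.4 equiv), i-Pr2NEt, CH2Cl2, 0 °C → rt
Reagents that add atoms: chloromethyl methyl ether, COCCl
Why: MOM protection of both phenols, which also installs the directing groups for the next lithiation.

**Step 13**
Reactants: 21 1,3-bis(methoxymethoxy)benzene, 19 4-[2-(diethoxymethyl)-3-formyl-4-(methoxymethoxy)-6-methylphenoxy]-2-methylbutan-2-yl acetate
Product: 23 4-[3-{[2,6-bis(methoxymethoxy)phenyl](hydroxy)methyl}-2-(diethoxymethyl)-4-(methoxymethoxy)-6-methylphenoxy]-2-methylbutan-2-yl acetate (racemic), via aryllithium 22 (not isolated)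
Conditions: n-BuLi, THF, 0 °C → rt; then added slowly to 19, THF, −78 °C; H2O
Reagents that add atoms: none
Why: Directed ortho-metalation at C2 between the two OMOM groups and 1,2-addition of the aryllithium to the aldehyde, which at −78 °C with inverse addition is much faster than attack on the hindered tert-alkyl acetate; the racemic carbinol centre is erased in the next step.

**Step 14**
Reactants: 23 racemic diaryl carbinol acetal (1.5 equiv), 10 methyl (1S)-1-hydroxy-8-(methoxymethoxy)-6-[(methoxymethoxy)methyl]-9-oxo-1,9-dihydrocyclopenta[b]chromene-1-carboxylate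
Product: 26 penta-MOM ether of aspergichromone B (exo adduct; MOM on the four phenols and the primary alcohol; tertiary OH free), via cyclic ethyl acetal 24 (not isolated), via isobenzofuran 25 (not isolated)
Conditions: PPTS (10 mol %), 4 Å MS, toluene, 80 °C
Reagents that add atoms: none
Why: Acid-catalysed ring closure to the cyclic acetal and 1,4-elimination of ethanol give the isobenzofuran, which is trapped in a Diels–Alder reaction: the unsubstituted diene terminus (largest HOMO coefficient, least hindered) bonds to C2 of 10 (δ-carbon of the dienone) and the aryl-bearing terminus to C3, the diene adds to the face of 10 carrying OH (anti to CO2Me), and hydrogen bonding of that OH to the furan oxygen plus reversibility at 80 °C favour the exo adduct, so all four new stereocentres are set relative to C1.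

**Step 15**
Reactants: 26 penta-MOM ether of aspergichromone B
Product: 27 aspergichromone B
Conditions: Me2BBr (excess), CH2Cl2, −78 °C; then sat. NaHCO3, THF, 0 °C
Reagents that add atoms: none
Why: Bromodimethylborane cleaves acetal-type MOM ethers at −78 °C through bromomethyl ethers that hydrolyse on work-up (Guindon deprotection), a temperature at which the bridging ether, the methyl ester and the tertiary acetate are not attacked and no stereocentre is touched.

## Compound list

1 | 3,5-dihydroxybenzyl alcohol | OCc1cc(O)cc(O)c1 | starting material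
2 | 1,3-bis(methoxymethoxy)-5-[(methoxymethoxy)methyl]benzene | COCOCc1cc(OCOC)cc(OCOC)c1 | intermediate
3 | [2,6-bis(methoxymethoxy)-4-[(methoxymethoxy)methyl]phenyl]lithium (not isolated) | [Li]c1c(OCOC)cc(COCOC)cc1OCOC | intermediate
4 | 1-[2,6-bis(methoxymethoxy)-4-[(methoxymethoxy)methyl]phenyl]ethan-1-one (not isolated) | CC(=O)c1c(OCOC)cc(COCOC)cc1OCOC | intermediate
5 | 1-[2-hydroxy-6-(methoxymethoxy)-4-[(methoxymethoxy)methyl]phenyl]ethan-1-one | CC(=O)c1c(O)cc(COCOC)cc1OCOC | intermediate
6 | (2E)-3-(dimethylamino)-1-[2-hydroxy-6-(methoxymethoxy)-4-[(methoxymethoxy)methyl]phenyl]but-2-en-1-one | CN(C)/C(C)=C/C(=O)c1c(O)cc(COCOC)cc1OCOC | intermediate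
7 | methyl 2-[5-(methoxymethoxy)-7-[(methoxymethoxy)methyl]-2-methyl-4-oxo-4H-chromen-3-yl]-2-oxoacetate | COC(=O)C(=O)c1c(C)oc2cc(COCOC)cc(OCOC)c2c1=O | intermediate
8 | methyl 2-[5-(methoxymethoxy)-7-[(methoxymethoxy)methyl]-2-[2-(N-methylanilino)ethyl]-4-oxo-4H-chromen-3-yl]-2-oxoacetate (not isolated) | COC(=O)C(=O)c1c(CCN(C)c2ccccc2)oc2cc(COCOC)cc(OCOC)c2c1=O | intermediate
9 | methyl 2-[2-ethenyl-5-(methoxymethoxy)-7-[(methoxymethoxy)methyl]-4-oxo-4H-chromen-3-yl]-2-oxoacetate | COC(=O)C(=O)c1c(C=C)oc2cc(COCOC)cc(OCOC)c2c1=O | intermediate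
10 | methyl (1S)-1-hydroxy-8-(methoxymethoxy)-6-[(methoxymethoxy)methyl]-9-oxo-1,9-dihydrocyclopenta[b]chromene-1-carboxylate | COC(=O)[C@@]1(O)c2c(oc3cc(COCOC)cc(OCOC)c3c2=O)C=C1 | intermediate
11 | 2,5-dimethoxy-4-methylbenzaldehyde | O=Cc1cc(OC)c(C)cc1OC | starting material
12 | 2,5-dihydroxy-4-methylbenzaldehyde | O=Cc1cc(O)c(C)cc1O | intermediate
13 | 3-methylbutane-1,3-diol | CC(C)(O)CCO | starting material
14 | 2-hydroxy-5-(3-hydroxy-3-methylbutoxy)-4-methylbenzaldehyde | O=Cc1cc(OCCC(C)(C)O)c(C)cc1O | intermediate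
15 | 5-(3-hydroxy-3-methylbutoxy)-2-(methoxymethoxy)-4-methylbenzaldehyde | O=Cc1cc(OCCC(C)(C)O)c(C)cc1OCOC | intermediate
16 | dilithium α-amino alkoxide of 15 (aldehyde masked by the trimethylethylenediamide; tertiary alkoxide) (not isolated) | [Li]OC(N(C)CCN(C)C)c1cc(OCCC(C)(C)O[Li])c(C)cc1OCOC | intermediate
17 | ortho-lithiated amino alkoxide (lithium at the ring carbon between the masked aldehyde and the ether) (not isolated) | [Li]OC(N(C)CCN(C)C)c1c([Li])c(OCCC(C)(C)O[Li])c(C)cc1OCOC | intermediate
18 | 2-(diethoxymethyl)-3-(3-hydroxy-3-methylbutoxy)-6-(methoxymethoxy)-4-methylbenzaldehyde | O=Cc1c(C(OCC)OCC)c(OCCC(C)(C)O)c(C)cc1OCOC | intermediate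
19 | 4-[2-(diethoxymethyl)-3-formyl-4-(methoxymethoxy)-6-methylphenoxy]-2-methylbutan-2-yl acetate | O=Cc1c(C(OCC)OCC)c(OCCC(C)(C)OC(C)=O)c(C)cc1OCOC | intermediate
20 | resorcinol | Oc1cccc(O)c1 | starting material
21 | 1,3-bis(methoxymethoxy)benzene | COCOc1cccc(OCOC)c1 | intermediate
22 | [2,6-bis(methoxymethoxy)phenyl]lithium (not isolated) | [Li]c1c(OCOC)cccc1OCOC | intermediate
23 | 4-[3-{[2,6-bis(methoxymethoxy)phenyl](hydroxy)methyl}-2-(diethoxymethyl)-4-(methoxymethoxy)-6-methylphenoxy]-2-methylbutan-2-yl acetate (racemic) | OC(c1c(OCOC)cccc1OCOC)c1c(C(OCC)OCC)c(OCCC(C)(C)OC(C)=O)c(C)cc1OCOC | intermediate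
24 | 4-({1-[2,6-bis(methoxymethoxy)phenyl]-3-ethoxy-7-(methoxymethoxy)-5-methyl-1,3-dihydro-2-benzofuran-4-yl}oxy)-2-methylbutan-2-yl acetate (cis/trans mixture; not isolated) | CCOC1OC(c2c(OCOC)cccc2OCOC)c2c(OCOC)cc(C)c(OCCC(C)(C)OC(C)=O)c21 | intermediate
25 | 4-({1-[2,6-bis(methoxymethoxy)phenyl]-7-(methoxymethoxy)-5-methyl-2-benzofuran-4-yl}oxy)-2-methylbutan-2-yl acetate (isobenzofuran; not isolated) | O1C(c2c(OCOC)cccc2OCOC)=C2C(OCOC)=CC(C)=C(OCCC(C)(C)OC(C)=O)C2=C1 | intermediate
26 | penta-MOM ether of aspergichromone B (exo adduct; configuration as in 27) | COC(=O)[C@@]1(O)c2c(oc3cc(COCOC)cc(OCOC)c3c2=O)[C@H]2[C@@H]1[C@H]1O[C@]2(c2c(OCOC)cccc2OCOC)c2c(OCOC)cc(C)c(OCCC(C)(C)OC(C)=O)c21 | intermediate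
27 | aspergichromone B (1S carbinol; cyclopentane exo-fused to the 1,4-epoxide; C1–OH on the bridge side) | COC(=O)[C@@]1(O)c2c(oc3cc(CO)cc(O)c3c2=O)[C@H]2[C@@H]1[C@H]1O[C@]2(c2c(O)cccc2O)c2c(O)cc(C)c(OCCC(C)(C)OC(C)=O)c21 | target

## Totals and risk

Total step count: 15. Longest linear sequence: 8 steps (1–6, 14, 15; the arm 7–11, 13, 14, 15 is equally long).

**Step 6 (carbene umpolung cyclisation; new reaction, enantioselectivity untested).** The fallback sets out from 7 and comes back at 10, using a classical acyl-anion ring closure instead. Condensation of 7 with DMF dimethyl acetal gives the enamine methyl 2-[2-[(E)-2-(dimethylamino)ethenyl]-5-(methoxymethoxy)-7-[(methoxymethoxy)methyl]-4-oxo-4H-chromen-3-yl]-2-oxoacetate F1. Mild aqueous acid frees the aldehyde methyl 2-[5-(methoxymethoxy)-7-[(methoxymethoxy)methyl]-4-oxo-2-(2-oxoethyl)-4H-chromen-3-yl]-2-oxoacetate F2. A chiral triazolium carbene then closes the ring by an intramolecular crossed benzoin reaction (Breslow acyl anion of the aldehyde onto the keto ester) to the ketol methyl (1R)-1-hydroxy-8-(methoxymethoxy)-6-[(methoxymethoxy)methyl]-2,9-dioxo-1,2,3,9-tetrahydrocyclopenta[b]chromene-1-carboxylate F3. NaBH4 at −40 °C reduces the cyclopentanone to the diol methyl (1R)-1,2-dihydroxy-8-(methoxymethoxy)-6-[(methoxymethoxy)methyl]-9-oxo-1,2,3,9-tetrahydrocyclopenta[b]chromene-1-carboxylate F4. MsCl/Et3N converts its secondary hydroxyl into the mesylate methyl (1R)-1-hydroxy-2-(methanesulfonyloxy)-8-(methoxymethoxy)-6-[(methoxymethoxy)methyl]-9-oxo-1,2,3,9-tetrahydrocyclopenta[b]chromene-1-carboxylate F5, and DBU eliminates it (E1cB) to 10.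

**Step 10 (poly-anionic Comins lithiation with an unusual, hindered orthoformate quench).** The fallback sets out from 15 and comes back at 25, replacing the mono-acetal by a carboxylation/lactone redox sequence. Compound 15 is lithiated in the same way but quenched with CO2 and acidified to the hydroxyphthalide 3-hydroxy-7-(3-hydroxy-3-methylbutoxy)-4-(methoxymethoxy)-6-methyl-2-benzofuran-1(3H)-one F6. Aryllithium 22 (3 equiv) adds to its open aldehyde form, and acid work-up lactonises to 3-[2,6-bis(methoxymethoxy)phenyl]-7-(3-hydroxy-3-methylbutoxy)-4-(methoxymethoxy)-6-methyl-2-benzofuran-1(3H)-one F7. DIBAL-H at −78 °C gives the lactol 3-[2,6-bis(methoxymethoxy)phenyl]-7-(3-hydroxy-3-methylbutoxy)-4-(methoxymethoxy)-6-methyl-1,3-dihydro-2-benzofuran-1-ol F8. Ac2O/DMAP acetylates both the lactol and the tertiary alcohol to 7-(3-acetoxy-3-methylbutoxy)-3-[2,6-bis(methoxymethoxy)phenyl]-4-(methoxymethoxy)-6-methyl-1,3-dihydro-2-benzofuran-1-yl acetate F9, which loses acetic acid under the conditions of step 14 to give isobenzofuran 25.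

**Step 14 (cycloaddition: exo/face selectivity and lifetime of the isobenzofuran).** The fallback sets out from 10 and 23 and comes back at 27, running the cycloaddition on the unprotected partners so that free hydroxyls steer it; it also removes the need for step 15. HCl/MeOH at 45 °C takes both MOM groups off 10 to give methyl (1S)-1,8-dihydroxy-6-(hydroxymethyl)-9-oxo-1,9-dihydrocyclopenta[b]chromene-1-carboxylate F10. Dowex 50W (H+)/MeOH at 35 °C takes the three aryl MOM groups off 23 and closes the cyclic methyl acetal 4-{[1-(2,6-dihydroxyphenyl)-7-hydroxy-3-methoxy-5-methyl-1,3-dihydro-2-benzofuran-4-yl]oxy}-2-methylbutan-2-yl acetate F11. Warming F10 with F11 in aqueous acetonitrile (acetate buffer, pH 5, 40–50 °C) generates the free isobenzofuran 4-{[1-(2,6-dihydroxyphenyl)-7-hydroxy-5-methyl-2-benzofuran-4-yl]oxy}-2-methylbutan-2-yl acetate F12, which adds to F10 in the biomimetic sense to give 27 directly.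

## Further compounds

F1 | step 6 | methyl 2-[2-[(E)-2-(dimethylamino)ethenyl]-5-(methoxymethoxy)-7-[(methoxymethoxy)methyl]-4-oxo-4H-chromen-3-yl]-2-oxoacetate | COC(=O)C(=O)c1c(/C=C/N(C)C)oc2cc(COCOC)cc(OCOC)c2c1=O
F2 | step 6 | methyl 2-[5-(methoxymethoxy)-7-[(methoxymethoxy)methyl]-4-oxo-2-(2-oxoethyl)-4H-chromen-3-yl]-2-oxoacetate | COC(=O)C(=O)c1c(CC=O)oc2cc(COCOC)cc(OCOC)c2c1=O
F3 | step 6 | methyl (1R)-1-hydroxy-8-(methoxymethoxy)-6-[(methoxymethoxy)methyl]-2,9-dioxo-1,2,3,9-tetrahydrocyclopenta[b]chromene-1-carboxylate | COC(=O)[C@@]1(O)c2c(oc3cc(COCOC)cc(OCOC)c3c2=O)CC1=O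
F4 | step 6 | methyl (1R)-1,2-dihydroxy-8-(methoxymethoxy)-6-[(methoxymethoxy)methyl]-9-oxo-1,2,3,9-tetrahydrocyclopenta[b]chromene-1-carboxylate (C2 epimers) | COC(=O)[C@@]1(O)c2c(oc3cc(COCOC)cc(OCOC)c3c2=O)CC1O
F5 | step 6 | methyl (1R)-1-hydroxy-2-(methanesulfonyloxy)-8-(methoxymethoxy)-6-[(methoxymethoxy)methyl]-9-oxo-1,2,3,9-tetrahydrocyclopenta[b]chromene-1-carboxylate (C2 epimers) | COC(=O)[C@@]1(O)c2c(oc3cc(COCOC)cc(OCOC)c3c2=O)CC1OS(C)(=O)=O
F6 | step 10 | 3-hydroxy-7-(3-hydroxy-3-methylbutoxy)-4-(methoxymethoxy)-6-methyl-2-benzofuran-1(3H)-one | OC1OC(=O)c2c(OCCC(C)(C)O)c(C)cc(OCOC)c12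
F7 | step 10 | 3-[2,6-bis(methoxymethoxy)phenyl]-7-(3-hydroxy-3-methylbutoxy)-4-(methoxymethoxy)-6-methyl-2-benzofuran-1(3H)-one (racemic) | O=C1OC(c2c(OCOC)cccc2OCOC)c2c(OCOC)cc(C)c(OCCC(C)(C)O)c12
F8 | step 10 | 3-[2,6-bis(methoxymethoxy)phenyl]-7-(3-hydroxy-3-methylbutoxy)-4-(methoxymethoxy)-6-methyl-1,3-dihydro-2-benzofuran-1-ol | OC1OC(c2c(OCOC)cccc2OCOC)c2c(OCOC)cc(C)c(OCCC(C)(C)O)c12
F9 | step 10 | 7-(3-acetoxy-3-methylbutoxy)-3-[2,6-bis(methoxymethoxy)phenyl]-4-(methoxymethoxy)-6-methyl-1,3-dihydro-2-benzofuran-1-yl acetate | CC(=O)OC1OC(c2c(OCOC)cccc2OCOC)c2c(OCOC)cc(C)c(OCCC(C)(C)OC(C)=O)c12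
F10 | step 14 | methyl (1S)-1,8-dihydroxy-6-(hydroxymethyl)-9-oxo-1,9-dihydrocyclopenta[b]chromene-1-carboxylate | COC(=O)[C@@]1(O)c2c(oc3cc(CO)cc(O)c3c2=O)C=C1
F11 | step 14 | 4-{[1-(2,6-dihydroxyphenyl)-7-hydroxy-3-methoxy-5-methyl-1,3-dihydro-2-benzofuran-4-yl]oxy}-2-methylbutan-2-yl acetate | COC1OC(c2c(O)cccc2O)c2c(O)cc(C)c(OCCC(C)(C)OC(C)=O)c21
F12 | step 14 | 4-{[1-(2,6-dihydroxyphenyl)-7-hydroxy-5-methyl-2-benzofuran-4-yl]oxy}-2-methylbutan-2-yl acetate | O1C(c2c(O)cccc2O)=C2C(O)=CC(C)=C(OCCC(C)(C)OC(C)=O)C2=C1
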